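The route rests on cutting C6′–C7′ of the saturated-lactone half (ring B), where C6′ and the lactone carbonyl C12′ stand 1,4 to each other through C7′–C11′: a C6′ acyl radical adds to the β-carbon C7′ of a C11′=C7′ butenolide. This single step closes ten-membered ring B, forms C6′–C7′ and sets C7′ anti to the C8′ side chain, leaving a C6′ enone for late reduction. Its precursor is an (S)-γ-substituted butenolide carrying an (E,E)-dienoyl phenylselenoester chain. The same vinyl iodide and the same closure give ring A after a [2,3]-Wittig–Still shift places C13′ on C1; C11′ enolate alkylation then joins the halves.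

Key step: step 13

Remark 1 (numbering): germacrane numbering; unprimed atoms are the α-methylene lactone half (ring A: 4E,9Z; 1S,6S,7S,8S), primed atoms the saturated lactone half (ring B: 1′(10′)E,4′E; 6′R,7′S,8′S,11′R); C13′ is the CH2 bridge between C11′ and C1, and "13-nor"/"13′-nor" marks a half that still lacks that carbon.
Remark 2 (configuration of the key-step precursor): with O > C7′ > C9′ > H the butenolide stereocentre C8′ of 20 is S, not R; it is the carbinol centre of (S)-epichlorohydrin carried through without inversion and becomes 8′S of the target.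
Remark 3 (reagents): (TMS)3SiH, N-(phenylseleno)phthalimide, Bu3SnCH2I, Zn(BH4)2 and Eschenmoser's salt are taken as available reagents.

Step 1
Reactants: 1 ethyl acetoacetate; 2 1-bromobut-2-yne
Product: 3 ethyl 3-oxooct-6-ynoate
Conditions: NaH, THF, 0 °C; n-BuLi, 0 °C; then 2, 0 °C → rt
Reagents that add atoms: none
Why: Weiler dianion alkylation, in which the more basic γ-carbanion of the acetoacetate dianion should attack the propargylic bromide selectively and lay down C14, C10 and C1–C6 of both chains.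

Step 2
Reactants: 3 ethyl 3-oxooct-6-ynoate
Product: 4 ethyl (2Z)-3-[(diethoxyphosphoryl)oxy]oct-2-en-6-ynoate
Conditions: NaH, Et2O, 0 °C; ClP(O)(OEt)2, 0 °C → rt
Reagents that add atoms: diethyl chlorophosphate, CCOP(=O)(Cl)OCC
Why: O-phosphorylation of the chelated sodium enolate of a β-keto ester is known to give the (Z)-enol phosphate, which fixes the geometry that step 3 hands on to C4=C5.

Step 3
Reactants: 4 ethyl (2Z)-3-[(diethoxyphosphoryl)oxy]oct-2-en-6-ynoate
Product: 5 ethyl (2E)-3-methyloct-2-en-6-ynoate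
Conditions: Me2CuLi, Et2O, −78 → −45 °C
Reagents that add atoms: lithium dimethylcuprate, [Li+].C[Cu-]C
Why: Cuprate substitution of the β-(phosphoryloxy) enoate (addition–elimination with retention) should place the new methyl group cis to the ester and so give the (E)-trisubstituted alkene.

Step 4
Reactants: 5 ethyl (2E)-3-methyloct-2-en-6-ynoate
Product: 6 (2E)-3-methyloct-2-en-6-yn-1-ol
Conditions: DIBAL-H (2.2 equiv), CH2Cl2, −78 °C; Rochelle salt
Reagents that add atoms: none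
Why: 1,2-Reduction of the enoate by DIBAL-H should give the allylic alcohol without touching the alkyne or the alkene geometry.

Step 5
Reactants: 6 (2E)-3-methyloct-2-en-6-yn-1-ol
Product: 7 tert-butyl{[(2E)-3-methyloct-2-en-6-yn-1-yl]oxy}diphenylsilane
Conditions: TBDPSCl, imidazole, DMF, rt
Reagents that add atoms: tert-butyl(chloro)diphenylsilane, CC(C)(C)[Si](Cl)(c1ccccc1)c1ccccc1
Why: Silylation gives an ether that should withstand t-BuLi, KH, n-BuLi and the aqueous acid of step 22, which a TBS ether would not.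

Step 6
Reactants: 7 tert-butyl{[(2E)-3-methyloct-2-en-6-yn-1-yl]oxy}diphenylsilane
Product: 8 tert-butyl{[(2E,6E)-7-iodo-3-methylocta-2,6-dien-1-yl]oxy}diphenylsilane
Conditions: Cp2Zr(H)Cl (2 equiv), THF, 50 °C; then I2, 0 °C
Reagents that add atoms: iodine, II
Why: syn-Hydrozirconation of the 2-alkyne with excess Schwartz reagent equilibrates zirconium to the less hindered methyl-bearing carbon, and iodinolysis with retention should give the (E)-2-iodoalkene that defines C1=C10 in both halves.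

Step 7
Reactants: 8 tert-butyl{[(2E,6E)-7-iodo-3-methylocta-2,6-dien-1-yl]oxy}diphenylsilane; 9 (S)-epichlorohydrin
Product: 11 (2S)-2-{(2E,6E)-8-[(tert-butyldiphenylsilyl)oxy]-2,6-dimethylocta-2,6-dien-1-yl}oxirane, via chlorohydrin 10 (not isolated)
Conditions: 8, t-BuLi (2 equiv), Et2O, −78 °C; MgBr2·OEt2; CuI (10 mol %), 9, THF, −40 → 0 °C; then K2CO3, MeOH, rt
Reagents that add atoms: none
Why: Copper-catalysed alkenyl Grignard opening of the epoxide at its CH2 group and base-induced closure of the chlorohydrin onto CH2Cl never break the C–O bond of the stereocentre, so C8′ takes its configuration from 9.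

Step 8
Reactants: 11 (2S)-2-{(2E,6E)-8-[(tert-butyldiphenylsilyl)oxy]-2,6-dimethylocta-2,6-dien-1-yl}oxirane; 12 (phenylsulfanyl)acetic acid
Product: 14 (5S)-5-{(2E,6E)-8-[(tert-butyldiphenylsilyl)oxy]-2,6-dimethylocta-2,6-dien-1-yl}-3-(phenylsulfanyl)oxolan-2-one, via hydroxy acid 13 (not isolated)
Conditions: 12, LDA (2.2 equiv), THF, −78 → 0 °C; 11, 0 °C → rt; aq. HCl; then PPTS (cat.), CH2Cl2, rt
Reagents that add atoms: none
Why: The dianion of 12 should open the terminal epoxide at C7′ (SN2) and the γ-hydroxy acid lactonises under mild acid, which forms C7′–C11′ and the lactone without touching C8′.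

Step 9
Reactants: 14 (5S)-5-{(2E,6E)-8-[(tert-butyldiphenylsilyl)oxy]-2,6-dimethylocta-2,6-dien-1-yl}-3-(phenylsulfanyl)oxolan-2-one
Product: 16 (5S)-5-{(2E,6E)-8-[(tert-butyldiphenylsilyl)oxy]-2,6-dimethylocta-2,6-dien-1-yl}furan-2(5H)-one, via sulfoxide 15 (not isolated)
Conditions: NaIO4, MeOH/THF/H2O, 0 °C; then toluene, CaCO3, 110 °C
Reagents that add atoms: none
Why: Periodate oxidises only sulfur and the thermal syn-elimination of the sulfoxide can take a hydrogen only from C7′, so the C11′=C7′ butenolide should form with C8′ intact.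

Step 10
Reactants: 16 (5S)-5-{(2E,6E)-8-[(tert-butyldiphenylsilyl)oxy]-2,6-dimethylocta-2,6-dien-1-yl}furan-2(5H)-one
Product: 17 (5S)-5-[(2E,6E)-8-hydroxy-2,6-dimethylocta-2,6-dien-1-yl]furan-2(5H)-one
Conditions: HF·pyridine, pyridine, THF, 0 °C → rt
Reagents that add atoms: none
Why: Buffered fluoride desilylation frees the allylic alcohol without a base that would enolise the butenolide at C8′.

Step 11
Reactants: 17 (5S)-5-[(2E,6E)-8-hydroxy-2,6-dimethylocta-2,6-dien-1-yl]furan-2(5H)-one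
Product: 19 (2E,6E)-3,7-dimethyl-8-[(2S)-5-oxo-2,5-dihydrofuran-2-yl]octa-2,6-dienoic acid, via enal 18 (not isolated)
Conditions: TEMPO (10 mol %), PhI(OAc)2, CH2Cl2, rt; then NaClO2, NaH2PO4, 2-methyl-2-butene, t-BuOH/H2O, 0 °C
Reagents that add atoms: sodium chlorite, [Na+].[O-]Cl=O
Why: TEMPO oxidation of the allylic alcohol and Pinnick oxidation of the enal are neutral to mildly acidic, so the 4′E geometry and the butenolide should both survive.

Step 12
Reactants: 19 (2E,6E)-3,7-dimethyl-8-[(2S)-5-oxo-2,5-dihydrofuran-2-yl]octa-2,6-dienoic acid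
Product: 20 Se-phenyl (2E,6E)-3,7-dimethyl-8-[(2S)-5-oxo-2,5-dihydrofuran-2-yl]octa-2,6-dieneselenoate
Conditions: N-(phenylseleno)phthalimide, Bu3P, CH2Cl2, −20 °C → rt
Reagents that add atoms: N-(phenylseleno)phthalimide, O=C1N([Se]c2ccccc2)C(=O)c2ccccc12
Why: Grieco selenoesterification activates the acid as an acyloxyphosphonium salt that is captured by phenylselenolate under neutral conditions, which the butenolide tolerates.

Step 13
Reactants: 20 Se-phenyl (2E,6E)-3,7-dimethyl-8-[(2S)-5-oxo-2,5-dihydrofuran-2-yl]octa-2,6-dieneselenoate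
Product: 21 (7′R,8′S)-6′-oxo-13′-norgermacra-1′(10′)E,4′E-dien-12′,8′-olide
Conditions: (TMS)3SiH (1.3 equiv), AIBN (0.2 equiv), added over 10 h to 20 (2 mM), benzene, 80 °C
Reagents that add atoms: none
Why: Tris(trimethylsilyl)silyl radicals take the phenylseleno group from 20 and release the C6′ dienoyl radical, which is nucleophilic and adds to the electron-poor β-carbon C7′ of the butenolide; the C11′ α-carbonyl radical then takes hydrogen from the silane and the chain goes on. The closest known reaction type is the macrocyclisation of selenoester-derived acyl radicals onto enones and enoates, combined with radical conjugate addition to γ-substituted butenolides. Ring B is closed in a 10-exo-trig mode through the new C6′–C7′ bond. The new stereocentre C7′ is controlled by C8′: the radical enters on the butenolide face opposite the C8′ side chain, which gives the trans ring fusion. The step needs ring closure to beat hydrogen transfer to the acyl radical and needs C4′=C5′ to keep its E geometry; slow addition of a slow hydrogen donor at high dilution and the two E-trisubstituted alkenes that pre-fold the tether work in that direction, and 6-exo or 7-endo attack on C1′=C10′ is impossible while C4′=C5′ stays E. No base is present, so the acidic C8′–H of the butenolide is never removed.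

Step 14
Reactants: 21 (7′R,8′S)-6′-oxo-13′-norgermacra-1′(10′)E,4′E-dien-12′,8′-olide
Product: 22 (6′R,7′S,8′S)-6′-hydroxy-13′-norgermacra-1′(10′)E,4′E-dien-12′,8′-olide
Conditions: NaBH4, CeCl3·7H2O, MeOH, −78 °C
Reagents that add atoms: none
Why: Luche 1,2-reduction, in which hydride should enter from the open peripheral face of the C6′ carbonyl of the crown-shaped (E,E)-cyclodecadienone and place the hydroxyl on the same side as the C8′ oxygen (6′R), while the lactone is left alone.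

Step 15
Reactants: 22 (6′R,7′S,8′S)-6′-hydroxy-13′-norgermacra-1′(10′)E,4′E-dien-12′,8′-olide
Product: 23 6′-O-(tert-butyldimethylsilyl) ether of 22
Conditions: TBSOTf, 2,6-lutidine, CH2Cl2, −78 °C
Reagents that add atoms: tert-butyldimethylsilyl trifluoromethanesulfonate, CC(C)(C)[Si](C)(C)OS(=O)(=O)C(F)(F)F
Why: Silyl triflate with a hindered base should silylate the secondary allylic alcohol at low temperature without ionising it, masking the hydroxyl for the enolate chemistry of steps 34 and 35.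

Step 16
Reactants: 24 methyl (4R)-2,2-dimethyl-1,3-dioxolane-4-carboxylate
Product: 25 (4R)-N-methoxy-N,2,2-trimethyl-1,3-dioxolane-4-carboxamide
Conditions: MeNH(OMe)·HCl, i-PrMgCl, THF, −20 °C
Reagents that add atoms: N,O-dimethylhydroxylamine hydrochloride, CNOC.Cl
Why: Weinreb amide formation with the chloromagnesium amide at low temperature should not epimerise the α-alkoxy stereocentre, which later becomes C8.

Step 17
Reactants: 8 tert-butyl{[(2E,6E)-7-iodo-3-methylocta-2,6-dien-1-yl]oxy}diphenylsilane; 25 (4R)-N-methoxy-N,2,2-trimethyl-1,3-dioxolane-4-carboxamide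
Product: 26 (2E,6E)-8-[(tert-butyldiphenylsilyl)oxy]-1-[(4R)-2,2-dimethyl-1,3-dioxolan-4-yl]-2,6-dimethylocta-2,6-dien-1-one
Conditions: 8, t-BuLi (2 equiv), Et2O, −78 °C; then 25, −78 → −20 °C
Reagents that add atoms: none
Why: Iodine–lithium exchange proceeds with retention of the (E) geometry and the alkenyllithium is acylated only once by the Weinreb amide because the chelated tetrahedral adduct survives until work-up.

Step 18
Reactants: 26 (2E,6E)-8-[(tert-butyldiphenylsilyl)oxy]-1-[(4R)-2,2-dimethyl-1,3-dioxolan-4-yl]-2,6-dimethylocta-2,6-dien-1-one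
Product: 27 (1S,2E,6E)-8-[(tert-butyldiphenylsilyl)oxy]-1-[(4R)-2,2-dimethyl-1,3-dioxolan-4-yl]-2,6-dimethylocta-2,6-dien-1-ol
Conditions: Zn(BH4)2, Et2O, −30 °C
Reagents that add atoms: none
Why: Chelation-controlled 1,2-reduction, in which zinc bridges the carbonyl and the α-oxygen of the dioxolane and hydride enters from the less hindered face of the chelate, should give the 1,2-anti allylic alcohol, the C9 configuration that step 20 needs.

Step 19
Reactants: 27 (1S,2E,6E)-8-[(tert-butyldiphenylsilyl)oxy]-1-[(4R)-2,2-dimethyl-1,3-dioxolan-4-yl]-2,6-dimethylocta-2,6-dien-1-ol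
Product: 28 tributylstannylmethyl ether of 27
Conditions: KH, THF, 0 °C; Bu3SnCH2I, 18-crown-6 (cat.), rt
Reagents that add atoms: tributyl(iodomethyl)stannane, CCCC[Sn](CCCC)(CCCC)CI
Why: Williamson etherification of the potassium alkoxide with the primary iodide installs the stannylmethyl group whose carbon becomes C13′.

Step 20
Reactants: 28 tributylstannylmethyl ether of 27
Product: 29 (2R,5E)-7-[(tert-butyldiphenylsilyl)oxy]-2-{(1Z)-1-[(4S)-2,2-dimethyl-1,3-dioxolan-4-yl]prop-1-en-2-yl}-5-methylhept-5-en-1-ol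
Conditions: n-BuLi, THF, −78 °C
Reagents that add atoms: none
Why: [2,3]-Wittig–Still rearrangement, in which tin–lithium exchange gives the α-alkoxymethyllithium that shifts suprafacially through the envelope in which the dioxolanyl group turns away from the C10 methyl (A1,2 strain), should form the (9Z) alkene and transfer the C9 configuration to C1, which gains the CH2OH group (C13′).

Step 21
Reactants: 29 (2R,5E)-7-[(tert-butyldiphenylsilyl)oxy]-2-{(1Z)-1-[(4S)-2,2-dimethyl-1,3-dioxolan-4-yl]prop-1-en-2-yl}-5-methylhept-5-en-1-ol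
Product: 30 4-methoxybenzyl ether of 29
Conditions: NaH, PMBCl, Bu4NI (cat.), DMF, 0 °C → rt
Reagents that add atoms: 4-methoxybenzyl chloride, COc1ccc(CCl)cc1
Why: Williamson etherification protects the primary alcohol as a PMB ether that should survive every step up to its oxidative release in step 32.

Step 22
Reactants: 30 4-methoxybenzyl ether of 29
Product: 31 (2S,3Z,5R,8E)-10-[(tert-butyldiphenylsilyl)oxy]-5-{[(4-methoxybenzyl)oxy]methyl}-4,8-dimethyldeca-3,8-diene-1,2-diol
Conditions: AcOH/H2O (4:1), 40 °C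
Reagents that add atoms: none
Why: Acid-catalysed hydrolysis of the terminal acetonide frees the C7,C8 diol while the TBDPS and PMB ethers are stable to aqueous acetic acid.

Step 23
Reactants: 31 (2S,3Z,5R,8E)-10-[(tert-butyldiphenylsilyl)oxy]-5-{[(4-methoxybenzyl)oxy]methyl}-4,8-dimethyldeca-3,8-diene-1,2-diol
Product: 33 (2S)-2-[(1Z,3R,6E)-8-[(tert-butyldiphenylsilyl)oxy]-3-{[(4-methoxybenzyl)oxy]methyl}-2,6-dimethylocta-1,6-dien-1-yl]oxirane, via tosylate 32 (not isolated)
Conditions: TsCl, Et3N, Bu2SnO (cat.), CH2Cl2, 0 °C; then K2CO3, MeOH, 0 °C → rt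
Reagents that add atoms: none
Why: Tin-catalysed sulfonylation selects the primary hydroxyl of the 1,2-diol and the C8 alkoxide then closes the epoxide by intramolecular Williamson displacement at C7, so the C8–O bond and its configuration are kept.

Step 24
Reactants: 33 (2S)-2-[(1Z,3R,6E)-8-[(tert-butyldiphenylsilyl)oxy]-3-{[(4-methoxybenzyl)oxy]methyl}-2,6-dimethylocta-1,6-dien-1-yl]oxirane; 12 (phenylsulfanyl)acetic acid
Product: 35 (5R)-5-[(1Z,3R,6E)-8-[(tert-butyldiphenylsilyl)oxy]-3-{[(4-methoxybenzyl)oxy]methyl}-2,6-dimethylocta-1,6-dien-1-yl]-3-(phenylsulfanyl)oxolan-2-one, via hydroxy acid 34 (not isolated)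
Conditions: 12, LDA (2.2 equiv), THF, −78 → 0 °C; 33, 0 °C → rt; aq. HCl; then PPTS (cat.), CH2Cl2, rt
Reagents that add atoms: none
Why: The dianion of 12 should attack the unhindered terminal carbon C7 of the vinyl epoxide (SN2, since SN2′ attack would have to occur at the fully substituted C10), and mild acid closes the lactone through the carboxyl group, leaving the allylic C8–O bond intact.

Step 25
Reactants: 35 (5R)-5-[(1Z,3R,6E)-8-[(tert-butyldiphenylsilyl)oxy]-3-{[(4-methoxybenzyl)oxy]methyl}-2,6-dimethylocta-1,6-dien-1-yl]-3-(phenylsulfanyl)oxolan-2-one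
Product: 37 (5R)-5-[(1Z,3R,6E)-8-[(tert-butyldiphenylsilyl)oxy]-3-{[(4-methoxybenzyl)oxy]methyl}-2,6-dimethylocta-1,6-dien-1-yl]furan-2(5H)-one, via sulfoxide 36 (not isolated)
Conditions: NaIO4, MeOH/THF/H2O, 0 °C; then toluene, CaCO3, 110 °C
Reagents that add atoms: none
Why: Sulfide oxidation and thermal syn-elimination of benzenesulfenic acid toward C7 should give the C11=C7 butenolide, as in step 9.

Step 26
Reactants: 37 (5R)-5-[(1Z,3R,6E)-8-[(tert-butyldiphenylsilyl)oxy]-3-{[(4-methoxybenzyl)oxy]methyl}-2,6-dimethylocta-1,6-dien-1-yl]furan-2(5H)-one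
Product: 38 (5R)-5-[(1Z,3R,6E)-8-hydroxy-3-{[(4-methoxybenzyl)oxy]methyl}-2,6-dimethylocta-1,6-dien-1-yl]furan-2(5H)-one
Conditions: HF·pyridine, pyridine, THF, 0 °C → rt
Reagents that add atoms: none
Why: Buffered fluoride desilylation frees the C6 allylic alcohol and should affect neither the PMB ether nor the butenolide.

Step 27
Reactants: 38 (5R)-5-[(1Z,3R,6E)-8-hydroxy-3-{[(4-methoxybenzyl)oxy]methyl}-2,6-dimethylocta-1,6-dien-1-yl]furan-2(5H)-one
Product: 40 (2E,6R,7Z)-6-{[(4-methoxybenzyl)oxy]methyl}-3,7-dimethyl-8-[(2R)-5-oxo-2,5-dihydrofuran-2-yl]octa-2,7-dienoic acid, via enal 39 (not isolated)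
Conditions: TEMPO (10 mol %), PhI(OAc)2, CH2Cl2, rt; then NaClO2, NaH2PO4, 2-methyl-2-butene, t-BuOH/H2O, 0 °C
Reagents that add atoms: sodium chlorite, [Na+].[O-]Cl=O
Why: TEMPO oxidation and Pinnick oxidation should raise C6 to the acid without isomerising C4=C5 or touching the PMB ether.

Step 28
Reactants: 40 (2E,6R,7Z)-6-{[(4-methoxybenzyl)oxy]methyl}-3,7-dimethyl-8-[(2R)-5-oxo-2,5-dihydrofuran-2-yl]octa-2,7-dienoic acid
Product: 41 Se-phenyl (2E,6R,7Z)-6-{[(4-methoxybenzyl)oxy]methyl}-3,7-dimethyl-8-[(2R)-5-oxo-2,5-dihydrofuran-2-yl]octa-2,7-dieneselenoate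
Conditions: N-(phenylseleno)phthalimide, Bu3P, CH2Cl2, −20 °C → rt
Reagents that add atoms: N-(phenylseleno)phthalimide, O=C1N([Se]c2ccccc2)C(=O)c2ccccc12
Why: Grieco selenoesterification under neutral conditions, as in step 12.

Step 29
Reactants: 41 Se-phenyl (2E,6R,7Z)-6-{[(4-methoxybenzyl)oxy]methyl}-3,7-dimethyl-8-[(2R)-5-oxo-2,5-dihydrofuran-2-yl]octa-2,7-dieneselenoate
Product: 42 (1R,7R,8S)-1-{[(4-methoxybenzyl)oxy]methyl}-6-oxo-13-norgermacra-4E,9Z-dien-12,8-olide
Conditions: (TMS)3SiH (1.3 equiv), AIBN (0.2 equiv), added over 10 h to 41 (2 mM), benzene, 80 °C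
Reagents that add atoms: none
Why: The same radical conjugate-addition macrocyclisation as in step 13, in which the C6 dienoyl radical should add 10-exo-trig to C7 of the butenolide on the face opposite the C8 alkenyl substituent (trans ring fusion), the (9Z) alkene serving as a turn in the tether, and the C11 radical is reduced by the silane.

Step 30
Reactants: 42 (1R,7R,8S)-1-{[(4-methoxybenzyl)oxy]methyl}-6-oxo-13-norgermacra-4E,9Z-dien-12,8-olide
Product: 43 (1R,6S,7S,8S)-6-hydroxy-1-{[(4-methoxybenzyl)oxy]methyl}-13-norgermacra-4E,9Z-dien-12,8-olide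
Conditions: L-Selectride, THF, −78 °C
Reagents that add atoms: none
Why: 1,2-Reduction with a bulky hydride, which should attack from the ring periphery anti to the C7–C8 bond (Felkin–Anh) and so place the hydroxyl cis to C11 and trans to the C8 oxygen (6S), while the lactone is not reduced at −78 °C.

Step 31
Reactants: 43 (1R,6S,7S,8S)-6-hydroxy-1-{[(4-methoxybenzyl)oxy]methyl}-13-norgermacra-4E,9Z-dien-12,8-olide
Product: 44 6-O-(tert-butyldimethylsilyl) ether of 43
Conditions: TBSOTf, 2,6-lutidine, CH2Cl2, −78 °C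
Reagents that add atoms: tert-butyldimethylsilyl trifluoromethanesulfonate, CC(C)(C)[Si](C)(C)OS(=O)(=O)C(F)(F)F
Why: Silylation of the secondary allylic alcohol masks it for the base-mediated steps 34 and 35.

Step 32
Reactants: 44 6-O-(tert-butyldimethylsilyl) ether of 43
Product: 45 6-O-(tert-butyldimethylsilyl)-1-(hydroxymethyl)-13-norgermacra-4E,9Z-dien-12,8-olide
Conditions: DDQ, CH2Cl2/pH 7 buffer, 0 °C
Reagents that add atoms: none
Why: Oxidative cleavage of the PMB ether by DDQ in buffered wet dichloromethane should free the primary alcohol and leave the silyl ether, the alkenes and the lactone alone.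

Step 33
Reactants: 45 6-O-(tert-butyldimethylsilyl)-1-(hydroxymethyl)-13-norgermacra-4E,9Z-dien-12,8-olide
Product: 46 trifluoromethanesulfonate of 45
Conditions: Tf2O, 2,6-lutidine, CH2Cl2, −78 °C; used at once
Reagents that add atoms: trifluoromethanesulfonic anhydride, O=S(=O)(OS(=O)(=O)C(F)(F)F)C(F)(F)F
Why: Triflation of the primary alcohol at low temperature with a hindered base gives the most reactive electrophile available for the β-branched C13′ carbon.

Step 34
Reactants: 23 6′-O-(tert-butyldimethylsilyl) ether of 22; 46 trifluoromethanesulfonate of 45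
Product: 47 6,6′-bis-O-(tert-butyldimethylsilyl) ether of the 13-nor dimer
Conditions: 23, LDA, THF, −78 °C; then 46, DMPU, −78 → −40 °C
Reagents that add atoms: none
Why: Alkylation of the lactone lithium enolate by the primary triflate, in which the electrophile should enter anti to the adjacent C7′ substituent so that C13′ ends trans to C6′ (11′R), and the fast reaction of a triflate at low temperature should outrun proton exchange with the ring A lactone.

Step 35
Reactants: 47 6,6′-bis-O-(tert-butyldimethylsilyl) ether of the 13-nor dimer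
Product: 50 6,6′-bis-O-(tert-butyldimethylsilyl) ether of the target, via Mannich base 48 (not isolated), via ammonium iodide 49 (not isolated)
Conditions: LDA (1.05 equiv), THF, −78 °C; CH2=NMe2+ I−, −78 → 0 °C; then MeI, MeOH, rt; then aq. NaHCO3, CH2Cl2, rt
Reagents that add atoms: N,N-dimethylmethyleneiminium iodide (Eschenmoser's salt), C=[N+](C)C.[I-]
Why: Kinetic deprotonation should occur at the unhindered C11 methylene of the ring A lactone and not at the tertiary C11′–H, and the Mannich reaction with Eschenmoser's salt, N-methylation and base-induced β-elimination of trimethylamine then give the exocyclic C11=C13 alkene.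

Step 36
Reactants: 50 6,6′-bis-O-(tert-butyldimethylsilyl) ether of the target
Product: 51 CNP0191625.1
Conditions: HF·pyridine, THF, 0 °C → rt
Reagents that add atoms: none
Why: Fluoride cleaves both secondary TBS ethers under conditions that the α-methylene lactone and the two cyclodecadienes should tolerate.

Compound list
1 | ethyl acetoacetate | CCOC(=O)CC(C)=O | starting material
2 | 1-bromobut-2-yne | CC#CCBr | starting material
3 | ethyl 3-oxooct-6-ynoate | CCOC(=O)CC(=O)CCC#CC | intermediate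
4 | ethyl (2Z)-3-[(diethoxyphosphoryl)oxy]oct-2-en-6-ynoate | CCOC(=O)/C=C(\OP(=O)(OCC)OCC)CCC#CC | intermediate
5 | ethyl (2E)-3-methyloct-2-en-6-ynoate | CCOC(=O)/C=C(\C)CCC#CC | intermediate
6 | (2E)-3-methyloct-2-en-6-yn-1-ol | OC/C=C(\C)CCC#CC | intermediate
7 | tert-butyl{[(2E)-3-methyloct-2-en-6-yn-1-yl]oxy}diphenylsilane | CC#CCC/C(C)=C/CO[Si](c1ccccc1)(c1ccccc1)C(C)(C)C | intermediate
8 | tert-butyl{[(2E,6E)-7-iodo-3-methylocta-2,6-dien-1-yl]oxy}diphenylsilane | C/C(I)=C\CC/C(C)=C/CO[Si](c1ccccc1)(c1ccccc1)C(C)(C)C | intermediate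
9 | (S)-epichlorohydrin | ClC[C@@H]1CO1 | starting material
10 | (2S,4E,8E)-10-[(tert-butyldiphenylsilyl)oxy]-1-chloro-4,8-dimethyldeca-4,8-dien-2-ol | ClC[C@@H](O)C/C(C)=C/CC/C(C)=C/CO[Si](c1ccccc1)(c1ccccc1)C(C)(C)C | intermediate (not isolated)
11 | (2S)-2-{(2E,6E)-8-[(tert-butyldiphenylsilyl)oxy]-2,6-dimethylocta-2,6-dien-1-yl}oxirane | O1C[C@@H]1C/C(C)=C/CC/C(C)=C/CO[Si](c1ccccc1)(c1ccccc1)C(C)(C)C | intermediate
12 | (phenylsulfanyl)acetic acid | OC(=O)CSc1ccccc1 | starting material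
13 | (4S,6E,10E)-12-[(tert-butyldiphenylsilyl)oxy]-4-hydroxy-6,10-dimethyl-2-(phenylsulfanyl)dodeca-6,10-dienoic acid (C2 epimers) | OC(=O)C(Sc1ccccc1)C[C@@H](O)C/C(C)=C/CC/C(C)=C/CO[Si](c1ccccc1)(c1ccccc1)C(C)(C)C | intermediate (not isolated)
14 | (5S)-5-{(2E,6E)-8-[(tert-butyldiphenylsilyl)oxy]-2,6-dimethylocta-2,6-dien-1-yl}-3-(phenylsulfanyl)oxolan-2-one (C3 epimers) | O=C1C(Sc2ccccc2)C[C@H](C/C(C)=C/CC/C(C)=C/CO[Si](c2ccccc2)(c2ccccc2)C(C)(C)C)O1 | intermediate
15 | (5S)-5-{(2E,6E)-8-[(tert-butyldiphenylsilyl)oxy]-2,6-dimethylocta-2,6-dien-1-yl}-3-(phenylsulfinyl)oxolan-2-one | O=C1C(S(=O)c2ccccc2)C[C@H](C/C(C)=C/CC/C(C)=C/CO[Si](c2ccccc2)(c2ccccc2)C(C)(C)C)O1 | intermediate (not isolated)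
16 | (5S)-5-{(2E,6E)-8-[(tert-butyldiphenylsilyl)oxy]-2,6-dimethylocta-2,6-dien-1-yl}furan-2(5H)-one | O=C1C=C[C@H](C/C(C)=C/CC/C(C)=C/CO[Si](c2ccccc2)(c2ccccc2)C(C)(C)C)O1 | intermediate
17 | (5S)-5-[(2E,6E)-8-hydroxy-2,6-dimethylocta-2,6-dien-1-yl]furan-2(5H)-one | O=C1C=C[C@H](C/C(C)=C/CC/C(C)=C/CO)O1 | intermediate
18 | (2E,6E)-3,7-dimethyl-8-[(2S)-5-oxo-2,5-dihydrofuran-2-yl]octa-2,6-dienal | O=C1C=C[C@H](C/C(C)=C/CC/C(C)=C/C=O)O1 | intermediate (not isolated)
19 | (2E,6E)-3,7-dimethyl-8-[(2S)-5-oxo-2,5-dihydrofuran-2-yl]octa-2,6-dienoic acid | O=C1C=C[C@H](C/C(C)=C/CC/C(C)=C/C(=O)O)O1 | intermediate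
20 | Se-phenyl (2E,6E)-3,7-dimethyl-8-[(2S)-5-oxo-2,5-dihydrofuran-2-yl]octa-2,6-dieneselenoate | O=C1C=C[C@H](C/C(C)=C/CC/C(C)=C/C(=O)[Se]c2ccccc2)O1 | intermediate
21 | (7′R,8′S)-6′-oxo-13′-norgermacra-1′(10′)E,4′E-dien-12′,8′-olide (trans-fused) | C1C(=O)O[C@H]2C/C(C)=C/CC/C(C)=C/C(=O)[C@@H]21 | intermediate
22 | (6′R,7′S,8′S)-6′-hydroxy-13′-norgermacra-1′(10′)E,4′E-dien-12′,8′-olide | C1C(=O)O[C@H]2C/C(C)=C/CC/C(C)=C/[C@@H](O)[C@@H]21 | intermediate
23 | 6′-O-(tert-butyldimethylsilyl) ether of 22 | C1C(=O)O[C@H]2C/C(C)=C/CC/C(C)=C/[C@@H](O[Si](C)(C)C(C)(C)C)[C@@H]21 | intermediate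
24 | methyl (4R)-2,2-dimethyl-1,3-dioxolane-4-carboxylate | COC(=O)[C@H]1COC(C)(C)O1 | starting material
25 | (4R)-N-methoxy-N,2,2-trimethyl-1,3-dioxolane-4-carboxamide | CON(C)C(=O)[C@H]1COC(C)(C)O1 | intermediate
26 | (2E,6E)-8-[(tert-butyldiphenylsilyl)oxy]-1-[(4R)-2,2-dimethyl-1,3-dioxolan-4-yl]-2,6-dimethylocta-2,6-dien-1-one | O=C([C@H]1COC(C)(C)O1)/C(C)=C/CC/C(C)=C/CO[Si](c1ccccc1)(c1ccccc1)C(C)(C)C | intermediate
27 | (1S,2E,6E)-8-[(tert-butyldiphenylsilyl)oxy]-1-[(4R)-2,2-dimethyl-1,3-dioxolan-4-yl]-2,6-dimethylocta-2,6-dien-1-ol (1,2-anti) | O[C@H]([C@H]1COC(C)(C)O1)/C(C)=C/CC/C(C)=C/CO[Si](c1ccccc1)(c1ccccc1)C(C)(C)C | intermediate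
28 | tributylstannylmethyl ether of 27 | CCCC[Sn](CCCC)(CCCC)CO[C@H]([C@H]1COC(C)(C)O1)/C(C)=C/CC/C(C)=C/CO[Si](c1ccccc1)(c1ccccc1)C(C)(C)C | intermediate
29 | (2R,5E)-7-[(tert-butyldiphenylsilyl)oxy]-2-{(1Z)-1-[(4S)-2,2-dimethyl-1,3-dioxolan-4-yl]prop-1-en-2-yl}-5-methylhept-5-en-1-ol | OC[C@H](CC/C(C)=C/CO[Si](c1ccccc1)(c1ccccc1)C(C)(C)C)/C(C)=C\[C@H]1COC(C)(C)O1 | intermediate
30 | 4-methoxybenzyl ether of 29 | COc1ccc(COC[C@H](CC/C(C)=C/CO[Si](c2ccccc2)(c2ccccc2)C(C)(C)C)/C(C)=C\[C@H]2COC(C)(C)O2)cc1 | intermediate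
31 | (2S,3Z,5R,8E)-10-[(tert-butyldiphenylsilyl)oxy]-5-{[(4-methoxybenzyl)oxy]methyl}-4,8-dimethyldeca-3,8-diene-1,2-diol | COc1ccc(COC[C@H](CC/C(C)=C/CO[Si](c2ccccc2)(c2ccccc2)C(C)(C)C)/C(C)=C\[C@H](O)CO)cc1 | intermediate
32 | 1-O-(4-methylbenzenesulfonyl) derivative of 31 | COc1ccc(COC[C@H](CC/C(C)=C/CO[Si](c2ccccc2)(c2ccccc2)C(C)(C)C)/C(C)=C\[C@H](O)COS(=O)(=O)c2ccc(C)cc2)cc1 | intermediate (not isolated)
33 | (2S)-2-[(1Z,3R,6E)-8-[(tert-butyldiphenylsilyl)oxy]-3-{[(4-methoxybenzyl)oxy]methyl}-2,6-dimethylocta-1,6-dien-1-yl]oxirane | COc1ccc(COC[C@H](CC/C(C)=C/CO[Si](c2ccccc2)(c2ccccc2)C(C)(C)C)/C(C)=C\[C@H]2CO2)cc1 | intermediate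
34 | (4R,5Z,7R,10E)-12-[(tert-butyldiphenylsilyl)oxy]-4-hydroxy-7-{[(4-methoxybenzyl)oxy]methyl}-6,10-dimethyl-2-(phenylsulfanyl)dodeca-5,10-dienoic acid (C2 epimers) | COc1ccc(COC[C@H](CC/C(C)=C/CO[Si](c2ccccc2)(c2ccccc2)C(C)(C)C)/C(C)=C\[C@H](O)CC(Sc2ccccc2)C(=O)O)cc1 | intermediate (not isolated)
35 | (5R)-5-[(1Z,3R,6E)-8-[(tert-butyldiphenylsilyl)oxy]-3-{[(4-methoxybenzyl)oxy]methyl}-2,6-dimethylocta-1,6-dien-1-yl]-3-(phenylsulfanyl)oxolan-2-one (C3 epimers) | COc1ccc(COC[C@H](CC/C(C)=C/CO[Si](c2ccccc2)(c2ccccc2)C(C)(C)C)/C(C)=C\[C@H]2CC(Sc3ccccc3)C(=O)O2)cc1 | intermediate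
36 | 3-(phenylsulfinyl) analogue (sulfoxide) of 35 | COc1ccc(COC[C@H](CC/C(C)=C/CO[Si](c2ccccc2)(c2ccccc2)C(C)(C)C)/C(C)=C\[C@H]2CC(S(=O)c3ccccc3)C(=O)O2)cc1 | intermediate (not isolated)
37 | (5R)-5-[(1Z,3R,6E)-8-[(tert-butyldiphenylsilyl)oxy]-3-{[(4-methoxybenzyl)oxy]methyl}-2,6-dimethylocta-1,6-dien-1-yl]furan-2(5H)-one | COc1ccc(COC[C@H](CC/C(C)=C/CO[Si](c2ccccc2)(c2ccccc2)C(C)(C)C)/C(C)=C\[C@H]2C=CC(=O)O2)cc1 | intermediate
38 | (5R)-5-[(1Z,3R,6E)-8-hydroxy-3-{[(4-methoxybenzyl)oxy]methyl}-2,6-dimethylocta-1,6-dien-1-yl]furan-2(5H)-one | COc1ccc(COC[C@H](CC/C(C)=C/CO)/C(C)=C\[C@H]2C=CC(=O)O2)cc1 | intermediate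
39 | (2E,6R,7Z)-6-{[(4-methoxybenzyl)oxy]methyl}-3,7-dimethyl-8-[(2R)-5-oxo-2,5-dihydrofuran-2-yl]octa-2,7-dienal | COc1ccc(COC[C@H](CC/C(C)=C/C=O)/C(C)=C\[C@H]2C=CC(=O)O2)cc1 | intermediate (not isolated)
40 | (2E,6R,7Z)-6-{[(4-methoxybenzyl)oxy]methyl}-3,7-dimethyl-8-[(2R)-5-oxo-2,5-dihydrofuran-2-yl]octa-2,7-dienoic acid | COc1ccc(COC[C@H](CC/C(C)=C/C(=O)O)/C(C)=C\[C@H]2C=CC(=O)O2)cc1 | intermediate
41 | Se-phenyl (2E,6R,7Z)-6-{[(4-methoxybenzyl)oxy]methyl}-3,7-dimethyl-8-[(2R)-5-oxo-2,5-dihydrofuran-2-yl]octa-2,7-dieneselenoate | COc1ccc(COC[C@H](CC/C(C)=C/C(=O)[Se]c2ccccc2)/C(C)=C\[C@H]2C=CC(=O)O2)cc1 | intermediate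
42 | (1R,7R,8S)-1-{[(4-methoxybenzyl)oxy]methyl}-6-oxo-13-norgermacra-4E,9Z-dien-12,8-olide (trans-fused) | C1C(=O)O[C@H]2/C=C(/C)[C@H](COCc3ccc(OC)cc3)CC/C(C)=C/C(=O)[C@H]12 | intermediate
43 | (1R,6S,7S,8S)-6-hydroxy-1-{[(4-methoxybenzyl)oxy]methyl}-13-norgermacra-4E,9Z-dien-12,8-olide | C1C(=O)O[C@H]2/C=C(/C)[C@H](COCc3ccc(OC)cc3)CC/C(C)=C/[C@H](O)[C@H]12 | intermediate
44 | 6-O-(tert-butyldimethylsilyl) ether of 43 | C1C(=O)O[C@H]2/C=C(/C)[C@H](COCc3ccc(OC)cc3)CC/C(C)=C/[C@H](O[Si](C)(C)C(C)(C)C)[C@H]12 | intermediate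
45 | 6-O-(tert-butyldimethylsilyl)-1-(hydroxymethyl)-13-norgermacra-4E,9Z-dien-12,8-olide | C1C(=O)O[C@H]2/C=C(/C)[C@H](CO)CC/C(C)=C/[C@H](O[Si](C)(C)C(C)(C)C)[C@H]12 | intermediate
46 | trifluoromethanesulfonate of 45 | C1C(=O)O[C@H]2/C=C(/C)[C@H](COS(=O)(=O)C(F)(F)F)CC/C(C)=C/[C@H](O[Si](C)(C)C(C)(C)C)[C@H]12 | intermediate
47 | 6,6′-bis-O-(tert-butyldimethylsilyl) ether of the 13-nor dimer (target without C13 and with both hydroxyls silylated) | C1C(=O)O[C@H]2/C=C(/C)[C@H](C[C@H]3C(=O)O[C@H]4C/C(C)=C/CC/C(C)=C/[C@@H](O[Si](C)(C)C(C)(C)C)[C@@H]43)CC/C(C)=C/[C@H](O[Si](C)(C)C(C)(C)C)[C@H]12 | intermediate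
48 | 13-(dimethylamino)-11,13-dihydro derivative of 50 (Mannich base, C11 epimers) | CN(C)CC1C(=O)O[C@H]2/C=C(/C)[C@H](C[C@H]3C(=O)O[C@H]4C/C(C)=C/CC/C(C)=C/[C@@H](O[Si](C)(C)C(C)(C)C)[C@@H]43)CC/C(C)=C/[C@H](O[Si](C)(C)C(C)(C)C)[C@H]12 | intermediate (not isolated)
49 | trimethylammonium iodide of 48 | C[N+](C)(C)CC1C(=O)O[C@H]2/C=C(/C)[C@H](C[C@H]3C(=O)O[C@H]4C/C(C)=C/CC/C(C)=C/[C@@H](O[Si](C)(C)C(C)(C)C)[C@@H]43)CC/C(C)=C/[C@H](O[Si](C)(C)C(C)(C)C)[C@H]12.[I-] | intermediate (not isolated)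
50 | 6,6′-bis-O-(tert-butyldimethylsilyl) ether of the target | C=C1C(=O)O[C@H]2/C=C(/C)[C@H](C[C@H]3C(=O)O[C@H]4C/C(C)=C/CC/C(C)=C/[C@@H](O[Si](C)(C)C(C)(C)C)[C@@H]43)CC/C(C)=C/[C@H](O[Si](C)(C)C(C)(C)C)[C@H]12 | intermediate
51 | CNP0191625.1 | C=C1C(=O)O[C@H]2/C=C(/C)[C@H](C[C@H]3C(=O)O[C@H]4C/C(C)=C/CC/C(C)=C/[C@@H](O)[C@@H]43)CC/C(C)=C/[C@H](O)[C@H]12 | target

Total step count: 36. Longest linear sequence: 26 steps (steps 1–6, 17–33, 34–36).

Steps most likely to fail

Step 13. The acyl radical may take hydrogen before it cyclises, giving the open-chain aldehyde. C4′=C5′ may also lose its geometry through the ketene-like resonance form of the dienoyl radical, which would open the way to six-membered closure, and the chain may oligomerise. The fallback makes the same C6′–C7′ bond by an anionic addition mild enough for the butenolide. It sets out from alcohol 17: Appel bromination (CBr4, PPh3, CH2Cl2) would give the allylic bromide F1, and Kornblum substitution (NaNO2, urea, DMF) the allylic nitro compound F2. Catalytic DBU in MeCN at high dilution would then close ring B by intramolecular nitro-Michael addition to C7′, again anti to the C8′ side chain, giving the 6′-nitro lactone F3. A McMurry–Nef reaction (aq. TiCl3, NH4OAc, THF) would return to the route at enone 21.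

Step 29. The same processes as in step 13 may intervene, and in addition the doubly allylic C8–H of the γ-alkenyl butenolide may be abstracted, diverting the chain. The fallback again replaces the radical closure by a nitronate closure and sets out from alcohol 38: Appel bromination would give the allylic bromide F4, and Kornblum substitution the allylic nitro compound F5. Catalytic DBU at high dilution would give the 6-nitro lactone F6 by Michael addition to C7 anti to the C8 alkenyl group. The McMurry–Nef reaction would return to the route at enone 42.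

Step 34. The enolate may act as a base and eliminate the triflate through its allylic C1–H, or exchange a proton with the ring A lactone before it is alkylated, so that the two halves do not join. The fallback replaces the SN2 union by an aldol union followed by deoxygenation and sets out from alcohol 45: Dess–Martin oxidation would give the aldehyde F7. Its addition at −78 °C to the lithium enolate of 23, again anti to the C7′ substituent, would give the β-hydroxy lactone F8. Phenyl chlorothionoformate and DMAP would give the thionocarbonate F9, and Barton–McCombie reduction (Bu3SnH, AIBN, toluene, 80 °C) would return to the route at 47.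

Further compounds
F1 | step 13 | (5S)-5-[(2E,6E)-8-bromo-2,6-dimethylocta-2,6-dien-1-yl]furan-2(5H)-one | O=C1C=C[C@H](C/C(C)=C/CC/C(C)=C/CBr)O1
F2 | step 13 | (5S)-5-[(2E,6E)-2,6-dimethyl-8-nitroocta-2,6-dien-1-yl]furan-2(5H)-one | O=C1C=C[C@H](C/C(C)=C/CC/C(C)=C/C[N+](=O)[O-])O1
F3 | step 13 | 6′-nitro-13′-norgermacra-1′(10′)E,4′E-dien-12′,8′-olide (trans-fused, C6′ epimers) | C1C(=O)O[C@H]2C/C(C)=C/CC/C(C)=C/C([N+](=O)[O-])[C@@H]21
F4 | step 29 | (5R)-5-[(1Z,3R,6E)-8-bromo-3-{[(4-methoxybenzyl)oxy]methyl}-2,6-dimethylocta-1,6-dien-1-yl]furan-2(5H)-one | COc1ccc(COC[C@H](CC/C(C)=C/CBr)/C(C)=C\[C@H]2C=CC(=O)O2)cc1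
F5 | step 29 | (5R)-5-[(1Z,3R,6E)-3-{[(4-methoxybenzyl)oxy]methyl}-2,6-dimethyl-8-nitroocta-1,6-dien-1-yl]furan-2(5H)-one | COc1ccc(COC[C@H](CC/C(C)=C/C[N+](=O)[O-])/C(C)=C\[C@H]2C=CC(=O)O2)cc1
F6 | step 29 | 1-{[(4-methoxybenzyl)oxy]methyl}-6-nitro-13-norgermacra-4E,9Z-dien-12,8-olide (trans-fused, C6 epimers) | C1C(=O)O[C@H]2/C=C(/C)[C@H](COCc3ccc(OC)cc3)CC/C(C)=C/C([N+](=O)[O-])[C@H]12
F7 | step 34 | 6-O-(tert-butyldimethylsilyl)-1-formyl-13-norgermacra-4E,9Z-dien-12,8-olide | C1C(=O)O[C@H]2/C=C(/C)[C@H](C=O)CC/C(C)=C/[C@H](O[Si](C)(C)C(C)(C)C)[C@H]12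
F8 | step 34 | 13′-hydroxy derivative of 47 (aldol adduct, C13′ epimers) | C1C(=O)O[C@H]2/C=C(/C)[C@H](C(O)[C@H]3C(=O)O[C@H]4C/C(C)=C/CC/C(C)=C/[C@@H](O[Si](C)(C)C(C)(C)C)[C@@H]43)CC/C(C)=C/[C@H](O[Si](C)(C)C(C)(C)C)[C@H]12
F9 | step 34 | 13′-O-(phenoxythiocarbonyl) derivative of F8 | C1C(=O)O[C@H]2/C=C(/C)[C@H](C(OC(=S)Oc3ccccc3)[C@H]3C(=O)O[C@H]4C/C(C)=C/CC/C(C)=C/[C@@H](O[Si](C)(C)C(C)(C)C)[C@@H]43)CC/C(C)=C/[C@H](O[Si](C)(C)C(C)(C)C)[C@H]12
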